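The plan rests on cutting the hydroazulene back to a cyclopentane-1,3-dione. In the cycloheptane, the C(=CH2) carbon and the CMe2 carbon sit on either side of the two ring-fusion CH carbons; written as ketones they are the two carbonyl carbons of a 1,3-dione pushed apart by two carbons. An intramolecular de Mayo reaction delivers this in one operation: [2+2] addition of the dione enol to a tethered Me2C=CH alkene closes the cyclopentane, and retro-aldol opening of the cyclobutanol enlarges the dione ring to the cis-fused cycloheptanedione, setting both ring-fusion centres. The precursor is a 2-substituted dione enol whose quaternary carbon already bears the methyl, a tert-butyl acetate arm and the homoprenyl tether.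

Key step: step 8

Remarks on the chemistry:
- The two-carbon arm of the photosubstrate is carried as a tert-butyl ester: it cannot acylate the enol oxygen, cannot act as the acyl acceptor in the dione-forming Claisen closure, and is bulkier than the methyl group it must be told apart from in the photocycloaddition.
- With the dione ring ranked first and the ester arm second, the quaternary carbon of the photosubstrate must be (S). (R)-4 provides it, because the ring cleavage of step 4 turns the carbonyl side into the ester arm and the carbinol side into the dione.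
- Assumption: methyl (R)-2-hydroxybut-3-enoate (19) is bought as the enantiopure vinylglycolate; in step 2 the ligand antipode that gives (R)-4 is used.

Step 1
Reactants: 1 3-ethoxycyclopent-2-en-1-one; 2 5-bromo-2-methylpent-2-ene
Product: 3 3-(4-methylpent-3-en-1-yl)cyclopent-2-en-1-one
Conditions: 2, Mg, THF; add 1, 0 °C → rt; then 1 M HCl, 0 °C
Reagents that add atoms: water, O
Why: Stork–Danheiser sequence, in which the Grignard reagent adds 1,2 to the vinylogous ester and acid hydrolysis of the enol ether with loss of water transposes the carbonyl to give the 3-substituted enone (no stereocentre).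

Step 2
Reactants: 3 3-(4-methylpent-3-en-1-yl)cyclopent-2-en-1-one
Product: 4 (R)-3-methyl-3-(4-methylpent-3-en-1-yl)cyclopentan-1-one
Conditions: Me3Al, Cu(OTf)2 (2 mol %), BINOL-derived bis(1-phenylethyl)amine phosphoramidite (4 mol %), Et2O, −30 °C; aq. NH4Cl
Reagents that add atoms: trimethylaluminium, C[Al](C)C
Why: Copper-catalysed asymmetric conjugate addition of Me3Al to a 3-substituted cyclic enone, a known way to β-quaternary ketones, in which the chiral ligand selects the enone face and so sets the quaternary centre as (R).

Step 3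
Reactants: 4 (R)-3-methyl-3-(4-methylpent-3-en-1-yl)cyclopentan-1-one
Product: 5 (4R)-2-hydroxy-4-methyl-4-(4-methylpent-3-en-1-yl)cyclopentan-1-one (both C2 epimers)
Conditions: LiN(iPr)2, THF, −78 °C; 2-(phenylsulfonyl)-3-phenyloxaziridine, −78 °C; cold aq. NH4Cl
Reagents that add atoms: 2-(phenylsulfonyl)-3-phenyloxaziridine, O=S(=O)(N1OC1c1ccccc1)c1ccccc1
Why: Davis enolate hydroxylation after kinetic deprotonation at the α-CH2 remote from the quaternary carbon; the carbinol centre is a mixture that step 4 destroys, and the cold neutral quench avoids an acyloin shift that would exchange the two arms.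

Step 4
Reactants: 5 (4R)-2-hydroxy-4-methyl-4-(4-methylpent-3-en-1-yl)cyclopentan-1-one
Product: 6 (R)-3,7-dimethyl-3-(2-oxoethyl)oct-6-enoic acid
Conditions: NaIO4, THF–H2O, rt
Reagents that add atoms: water, O
Why: Periodate cleavage of the α-hydroxy ketone through its hydrate turns the carbonyl carbon into CO2H and the carbinol carbon into CHO, so the two arms of the untouched quaternary carbon become different while the trisubstituted alkene is left alone.

Step 5
Reactants: 6 (R)-3,7-dimethyl-3-(2-oxoethyl)oct-6-enoic acid
Product: 7 tert-butyl (R)-3,7-dimethyl-3-(2-oxoethyl)oct-6-enoate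
Conditions: tert-butyl 2,2,2-trichloroacetimidate, CH2Cl2–cyclohexane, rt
Reagents that add atoms: tert-butyl 2,2,2-trichloroacetimidate, CC(C)(C)OC(=N)C(Cl)(Cl)Cl
Why: Imidate esterification, in which the carboxylic acid protonates the imidate and captures the tert-butyl group under conditions that leave aldehyde and alkene untouched.

Step 6
Reactants: 7 tert-butyl (R)-3,7-dimethyl-3-(2-oxoethyl)oct-6-enoate; 8 methyl acrylate
Product: 9 1-tert-butyl 8-methyl (R)-3-methyl-3-(4-methylpent-3-en-1-yl)-5-oxooctanedioate
Conditions: 3-benzyl-5-(2-hydroxyethyl)-4-methylthiazolium chloride (15 mol %), Et3N, 1,4-dioxane, 80 °C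
Reagents that add atoms: none
Why: Stetter reaction, in which the thiazolylidene converts the aldehyde into an acyl-anion equivalent that adds 1,4 to the acrylate to give the γ-keto ester; self-aldolisation of this neopentyl-type aldehyde is slow.

Step 7
Reactants: 9 1-tert-butyl 8-methyl (R)-3-methyl-3-(4-methylpent-3-en-1-yl)-5-oxooctanedioate
Product: 10 tert-butyl (S)-3-(2-hydroxy-5-oxocyclopent-1-en-1-yl)-3,7-dimethyloct-6-enoate
Conditions: KOtBu (2.2 equiv), THF, 0 → 50 °C; cold 1 M HCl
Reagents that add atoms: none
Why: Intramolecular Claisen (Dieckmann-type) condensation of the ketone enolate next to the quaternary carbon onto the methyl ester closes the five-membered ring and is driven by the 1,3-dione enolate; the hindered tert-butyl ester does not serve as acceptor for the competing six-ring closure.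

Step 8
Reactants: 10 tert-butyl (S)-3-(2-hydroxy-5-oxocyclopent-1-en-1-yl)-3,7-dimethyloct-6-enoate
Product: 12 tert-butyl 2-[(1S,3aR,8aR)-1,4,4-trimethyl-5,8-dioxodecahydroazulen-1-yl]acetate, via cyclobutanol photoadduct 11 (not isolated)
Conditions: hν (254 nm, quartz), degassed MeCN (0.005 M), 10 °C
Reagents that add atoms: none
Why: Excitation of the enolised dione (an enone chromophore) first bonds dione C2 to the internal CH of the Me2C=CH alkene (1,5-closure by the rule of five, forming the cyclopentane), then the tertiary Me2C radical recombines with the enol carbon to close the cyclobutane; β-hydroxy ketone 11 undergoes strain-driven retro-aldol cleavage of the bond shared by the four-membered and the old five-membered ring, which grows the latter by two carbons into the cycloheptane-1,4-dione. This is the intramolecular de Mayo reaction known for cyclic 1,3-dione enols bearing a tethered alkene. The ring-fusion CH next to CMe2 is set in the first bond formation: in the chair-like closure the larger CH2CO2tBu arm of the pre-set quaternary carbon lies pseudo-equatorial, so the Me2C terminus ends cis to the methyl and trans to the arm. The ring-fusion CH next to the ketone is set afterwards, when the enol left by the retro-aldol step is protonated on the face away from the CMe2 carbon, giving the cis fusion. The step needs the straight regiochemistry, secured by the three-atom tether and the tertiary radical, and facial selectivity, for which the bulky non-lactonising tert-butyl ester and the hydrogen-bond-accepting solvent are chosen. Light of 254 nm is absorbed by the enol and hardly by the product ketones, which limits secondary Norrish α-cleavage.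

Step 9
Reactants: 12 tert-butyl 2-[(1S,3aR,8aR)-1,4,4-trimethyl-5,8-dioxodecahydroazulen-1-yl]acetate
Product: 13 tert-butyl 2-[(1S,3aR,8aS)-1,4,4-trimethyl-8-methylidene-5-oxodecahydroazulen-1-yl]acetate
Conditions: Zn, CH2Br2, TiCl4, THF–CH2Cl2, 0 °C → rt
Reagents that add atoms: dibromomethane, BrCBr
Why: Takai–Lombardo methylenation, whose non-basic Zn/Ti reagent olefinates the less hindered ketone (flanked by CH and CH2) and leaves the neopentyl ketone beside CMe2 and the ester; no enolate is formed, so the adjacent ring-fusion centre is retained.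

Step 10
Reactants: 13 tert-butyl 2-[(1S,3aR,8aS)-1,4,4-trimethyl-8-methylidene-5-oxodecahydroazulen-1-yl]acetate
Product: 14 2-[(1S,3aR,8aS)-1,4,4-trimethyl-8-methylidenedecahydroazulen-1-yl]acetic acid
Conditions: N2H4·H2O, KOH, diethylene glycol, 130 → 200 °C; then aq. HCl, 0 °C
Reagents that add atoms: potassium hydroxide, [K+].[OH-]
Why: Wolff–Kishner reduction (Huang–Minlon) converts the ketone beside the gem-dimethyl carbon into CH2 through its hydrazone, as is routine for 2,2-dimethyl ketones, and the hot hydroxide also cleaves the tert-butyl ester; no stereocentre is α to the carbonyl.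

Step 11
Reactants: 14 2-[(1S,3aR,8aS)-1,4,4-trimethyl-8-methylidenedecahydroazulen-1-yl]acetic acid
Product: 15 2-[(1S,3aR,8aS)-1,4,4-trimethyl-8-methylidenedecahydroazulen-1-yl]ethan-1-ol
Conditions: LiAlH4, THF, 0 °C → reflux; aq. NaOH work-up
Reagents that add atoms: none
Why: Hydride reduction of the carboxylic acid to the primary alcohol, which does not touch the isolated 1,1-disubstituted alkene.

Step 12
Reactants: 15 2-[(1S,3aR,8aS)-1,4,4-trimethyl-8-methylidenedecahydroazulen-1-yl]ethan-1-ol
Product: 16 2-[(1S,3aR,8aS)-1,4,4-trimethyl-8-methylidenedecahydroazulen-1-yl]acetaldehyde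
Conditions: Dess–Martin periodinane, NaHCO3, CH2Cl2, rt
Reagents that add atoms: none
Why: Dess–Martin oxidation stops at the aldehyde and is inert toward the alkene; the α-carbon is a CH2 on a quaternary carbon, so nothing can epimerise.

Step 13
Reactants: 16 2-[(1S,3aR,8aS)-1,4,4-trimethyl-8-methylidenedecahydroazulen-1-yl]acetaldehyde
Product: 18 methyl enol ether of 16 (2-methoxyethenyl group on the quaternary carbon; E/Z mixture), via dimethyl acetal 17 (not isolated)
Conditions: HC(OMe)3, TMSOTf (2 mol %), CH2Cl2, −78 → 0 °C; then iPr2NEt, TMSOTf (1.3 equiv), 0 °C → rt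
Reagents that add atoms: trimethyl orthoformate, COC(OC)OC
Why: Acetalisation followed by Gassman-type elimination of methanol from the dimethyl acetal (silyl triflate with a hindered amine) gives the enol ether, whose geometry is immaterial because the next step destroys it.

Step 14
Reactants: 19 methyl (R)-2-hydroxybut-3-enoate; 20 tert-butyl acrylate
Product: 21 5-tert-butyl 1-methyl (2R,3E)-2-hydroxypent-3-enedioate
Conditions: second-generation Hoveyda–Grubbs catalyst (3 mol %), 20 (3 equiv), CH2Cl2, 40 °C
Reagents that add atoms: none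
Why: Olefin cross-metathesis of the terminal alkene with the electron-poor acrylate gives the (E)-enoate and does not involve the carbinol stereocentre.

Step 15
Reactants: 18 methyl enol ether of 16; 21 5-tert-butyl 1-methyl (2R,3E)-2-hydroxypent-3-enedioate
Product: 22 mixed bromoacetal (CHBr on the quaternary carbon; acetal carbon bearing OMe and the oxygen of 21; mixture at both new centres)
Conditions: NBS (1.05 equiv), 21 (1.5 equiv), CH2Cl2, −78 → −20 °C
Reagents that add atoms: N-bromosuccinimide, O=C1CCC(=O)N1Br
Why: Bromoacetalisation as in the Ueno–Stork protocol, in which bromonium attack on the electron-rich enol ether (far faster than on the 1,1-disubstituted alkene or the enoate) gives an oxocarbenium ion that the hydroxyl of 21 captures; both new centres are lost later.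

Step 16
Reactants: 22 mixed bromoacetal
Product: 23 2-methoxytetrahydrofuran with the hydroazulenyl group at C3, CH2CO2tBu at C4 (cis to it) and CO2Me at C5 (trans to the C4 side chain)
Conditions: Bu3SnH (slow addition), AIBN, benzene, 80 °C
Reagents that add atoms: none
Why: Ueno–Stork 5-exo-trig radical cyclisation onto the β-carbon of the enoate through a chair-like transition state, in which the CO2Me on the carbinol carbon lies pseudo-equatorial (new side chain trans to it) and the tert-alkyl group on the radical carbon points outward (cis to the side chain, Beckwith guidelines), so both new centres follow from the stereocentre of 19.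

Step 17
Reactants: 23 2-methoxytetrahydrofuran acetal
Product: 24 methyl 8-(hydroazulenyl)-3-oxo-2,7-dioxabicyclo[3.2.1]octane-6-carboxylate (ester exo; hydroazulenyl group syn to the lactone bridge)
Conditions: TMSOTf, 2,6-lutidine, CH2Cl2, −40 → 0 °C
Reagents that add atoms: none
Why: Ionisation of the methyl acetal to the oxocarbenium ion and capture by the carbonyl oxygen of the cis-placed tert-butyl ester with loss of isobutene (cation-triggered lactonisation) gives the bridged acyloxy acetal, and the bridge can only close on the face of the side chain, which fixes the acetal carbon.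

Step 18
Reactants: 24 bicyclic lactone
Product: 26 target (CNP0215240.1), via hydroxy lactone 25 (not isolated)
Conditions: KN(SiMe3)2, THF, −78 °C; 2-(phenylsulfonyl)-3-phenyloxaziridine, −78 °C; then Ac2O, DMAP, −78 → 0 °C
Reagents that add atoms: 2-(phenylsulfonyl)-3-phenyloxaziridine, O=S(=O)(N1OC1c1ccccc1)c1ccccc1; acetic anhydride, CC(=O)OC(C)=O
Why: Davis hydroxylation of the lactone enolate (the lactone CH2 is the most acidic position) takes place on the face away from the tert-alkyl group that leans over the lactone bridge from the one-atom bridge, placing oxygen on the side of the CH(CO2Me)–O bridge as required, and the alkoxide is acetylated in the same flask.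

Compound list
1 | 3-ethoxycyclopent-2-en-1-one | CCOC1=CC(=O)CC1 | starting material
2 | 5-bromo-2-methylpent-2-ene | CC(C)=CCCBr | starting material
3 | 3-(4-methylpent-3-en-1-yl)cyclopent-2-en-1-one | CC(C)=CCCC1=CC(=O)CC1 | intermediate
4 | (R)-3-methyl-3-(4-methylpent-3-en-1-yl)cyclopentan-1-one | O=C1C[C@](C)(CCC=C(C)C)CC1 | intermediate
5 | (4R)-2-hydroxy-4-methyl-4-(4-methylpent-3-en-1-yl)cyclopentan-1-one (C2 epimers) | O=C1C[C@](C)(CCC=C(C)C)CC1O | intermediate
6 | (R)-3,7-dimethyl-3-(2-oxoethyl)oct-6-enoic acid | OC(=O)C[C@](C)(CCC=C(C)C)CC=O | intermediate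
7 | tert-butyl (R)-3,7-dimethyl-3-(2-oxoethyl)oct-6-enoate | CC(C)(C)OC(=O)C[C@](C)(CCC=C(C)C)CC=O | intermediate
8 | methyl acrylate | C=CC(=O)OC | starting material
9 | 1-tert-butyl 8-methyl (R)-3-methyl-3-(4-methylpent-3-en-1-yl)-5-oxooctanedioate | CC(C)(C)OC(=O)C[C@](C)(CCC=C(C)C)CC(=O)CCC(=O)OC | intermediate
10 | tert-butyl (S)-3-(2-hydroxy-5-oxocyclopent-1-en-1-yl)-3,7-dimethyloct-6-enoate | O=C1CCC(O)=C1[C@](C)(CC(=O)OC(C)(C)C)CCC=C(C)C | intermediate
11 | cyclobutanol photoadduct (tricyclic β-hydroxy ketone; cyclobutane cis-fused to both five-membered rings) | O=C1CC[C@@]2(O)C(C)(C)[C@@H]3CC[C@@](C)(CC(=O)OC(C)(C)C)[C@]123 | intermediate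
12 | tert-butyl 2-[(1S,3aR,8aR)-1,4,4-trimethyl-5,8-dioxodecahydroazulen-1-yl]acetate (cis-fused; ester arm cis to both ring-fusion hydrogens) | O=C1CCC(=O)C(C)(C)[C@@H]2CC[C@@](C)(CC(=O)OC(C)(C)C)[C@H]12 | intermediate
13 | tert-butyl 2-[(1S,3aR,8aS)-1,4,4-trimethyl-8-methylidene-5-oxodecahydroazulen-1-yl]acetate | C=C1CCC(=O)C(C)(C)[C@@H]2CC[C@@](C)(CC(=O)OC(C)(C)C)[C@H]12 | intermediate
14 | 2-[(1S,3aR,8aS)-1,4,4-trimethyl-8-methylidenedecahydroazulen-1-yl]acetic acid | C=C1CCCC(C)(C)[C@@H]2CC[C@@](C)(CC(=O)O)[C@H]12 | intermediate
15 | 2-[(1S,3aR,8aS)-1,4,4-trimethyl-8-methylidenedecahydroazulen-1-yl]ethan-1-ol | C=C1CCCC(C)(C)[C@@H]2CC[C@@](C)(CCO)[C@H]12 | intermediate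
16 | 2-[(1S,3aR,8aS)-1,4,4-trimethyl-8-methylidenedecahydroazulen-1-yl]acetaldehyde | C=C1CCCC(C)(C)[C@@H]2CC[C@@](C)(CC=O)[C@H]12 | intermediate
17 | dimethyl acetal of 16 | C=C1CCCC(C)(C)[C@@H]2CC[C@@](C)(CC(OC)OC)[C@H]12 | intermediate
18 | methyl enol ether of 16 (E/Z mixture) | C=C1CCCC(C)(C)[C@@H]2CC[C@@](C)(C=COC)[C@H]12 | intermediate
19 | methyl (R)-2-hydroxybut-3-enoate | COC(=O)[C@H](O)C=C | starting material
20 | tert-butyl acrylate | C=CC(=O)OC(C)(C)C | starting material
21 | 5-tert-butyl 1-methyl (2R,3E)-2-hydroxypent-3-enedioate | COC(=O)[C@H](O)/C=C/C(=O)OC(C)(C)C | intermediate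
22 | mixed bromoacetal of 18 and 21 (mixture at CHBr and at the acetal carbon) | C=C1CCCC(C)(C)[C@@H]2CC[C@@](C)(C(Br)C(OC)O[C@@H](C(=O)OC)/C=C/C(=O)OC(C)(C)C)[C@H]12 | intermediate
23 | 2-methoxytetrahydrofuran: hydroazulenyl at C3, CH2CO2tBu at C4 (cis), CO2Me at C5 (trans to the C4 chain); acetal epimers | C=C1CCCC(C)(C)[C@@H]2CC[C@@](C)([C@@H]3C(OC)O[C@@H](C(=O)OC)[C@@H]3CC(=O)OC(C)(C)C)[C@H]12 | intermediate
24 | methyl 8-(hydroazulenyl)-3-oxo-2,7-dioxabicyclo[3.2.1]octane-6-carboxylate | C=C1CCCC(C)(C)[C@@H]2CC[C@@](C)([C@@H]3[C@@H]4OC(=O)C[C@H]3[C@H](C(=O)OC)O4)[C@H]12 | intermediate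
25 | 4-hydroxy derivative of 24 (hydroxyl on the side of the CH(CO2Me)–O bridge) | C=C1CCCC(C)(C)[C@@H]2CC[C@@](C)([C@@H]3[C@@H]4OC(=O)[C@@H](O)[C@H]3[C@H](C(=O)OC)O4)[C@H]12 | intermediate
26 | CNP0215240.1 (4-acetoxy derivative of 24) | C=C1CCCC(C)(C)[C@@H]2CC[C@@](C)([C@@H]3[C@@H]4OC(=O)[C@@H](OC(C)=O)[C@H]3[C@H](C(=O)OC)O4)[C@H]12 | target

Total step count: 18. Longest linear sequence: 17 (steps 1–13 and 15–18; step 14 prepares the coupling partner).

Steps most likely to fail

Step 8. The first bond formation may discriminate poorly between the methyl group and the ester arm of the quaternary carbon, and over-irradiation may degrade the diketone. The fallback separates the photocycloaddition from the fragmentation. It sets out from 10: acetylation (Ac2O, Et3N, DMAP) would give tert-butyl (S)-3-(2-acetoxy-5-oxocyclopent-1-en-1-yl)-3,7-dimethyloct-6-enoate F1, whose acetoxy group adds bulk on the enol-carbon side and removes the enol hydroxyl altogether. Irradiation of F1 (254 nm, MeCN) would give the cyclobutyl acetate F2, a stable tricycle that can be purified and freed of the epimer at the new ring-fusion CH. K2CO3 in methanol then removes the acetate and triggers the retro-aldol opening under defined protonating conditions, returning to the route at 12.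

Step 16. The bulky radical may close with eroded cis selectivity between the tert-alkyl group and the new side chain, or be reduced before it cyclises. The fallback builds the same tetrahydrofuran by anionic chemistry. It sets out from 14:
- The dianion of 14 (LiN(iPr)2, 2 equiv) opens (R)-tert-butyldimethylsilyl glycidyl ether at its CH2 terminus, and lactonisation (TsOH) gives the α-(hydroazulenyl)-γ-(silyloxymethyl)butyrolactone F3.
- Dehydrogenation (LiN(iPr)2, then N-tert-butylbenzenesulfinimidoyl chloride) gives the butenolide F4.
- LiCH2CO2tBu adds to the β-carbon of F4 anti to the silyloxymethyl group, and the resulting enolate is protonated by 2,6-di-tert-butyl-4-methylphenol on the face away from the new side chain, giving the cis-α,β-disubstituted lactone F5.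
- iBu2AlH (−78 °C) followed by CSA in methanol converts F5 into the methyl acetal with loss of the silyl group, the hydroxymethyl tetrahydrofuran F6.
- TEMPO with PhI(OAc)2 in aqueous MeCN gives the carboxylic acid F7, and TMSCHN2 returns to the route at 23.

Step 18. The base may deprotonate next to the methyl ester instead of the lactone, or the enolate of the acyloxy acetal may fragment. The fallback brings the oxygen in before the bicycle is closed. It sets out from 23: deprotonation of the tert-butyl ester (LiN(iPr)2, −78 °C) and reagent-controlled oxidation with the matching enantiomer of (camphorsulfonyl)oxaziridine would give the α-hydroxy tert-butyl ester F8. Ac2O with pyridine gives the α-acetoxy ester F9, and the lactonisation conditions of step 17 (TMSOTf, 2,6-lutidine) close the bicycle, returning to the route at 26.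

Further compounds
F1 | step 8 | tert-butyl (S)-3-(2-acetoxy-5-oxocyclopent-1-en-1-yl)-3,7-dimethyloct-6-enoate | O=C1CCC(OC(C)=O)=C1[C@](C)(CC(=O)OC(C)(C)C)CCC=C(C)C
F2 | step 8 | acetate of cyclobutanol photoadduct 11 | O=C1CC[C@@]2(OC(C)=O)C(C)(C)[C@@H]3CC[C@@](C)(CC(=O)OC(C)(C)C)[C@]123
F3 | step 16 | 3-(hydroazulenyl)-5-[(tert-butyldimethylsilyloxy)methyl]dihydrofuran-2(3H)-one (epimers at C3) | C=C1CCCC(C)(C)[C@@H]2CC[C@@](C)(C3C[C@H](CO[Si](C)(C)C(C)(C)C)OC3=O)[C@H]12
F4 | step 16 | 3-(hydroazulenyl)-5-[(tert-butyldimethylsilyloxy)methyl]furan-2(5H)-one | C=C1CCCC(C)(C)[C@@H]2CC[C@@](C)(C3=C[C@H](CO[Si](C)(C)C(C)(C)C)OC3=O)[C@H]12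
F5 | step 16 | cis-3-(hydroazulenyl)-4-(2-tert-butoxy-2-oxoethyl)-5-[(tert-butyldimethylsilyloxy)methyl]dihydrofuran-2(3H)-one (C4 chain trans to C5 substituent) | C=C1CCCC(C)(C)[C@@H]2CC[C@@](C)([C@H]3[C@@H](CC(=O)OC(C)(C)C)[C@H](CO[Si](C)(C)C(C)(C)C)OC3=O)[C@H]12
F6 | step 16 | 5-(hydroxymethyl) analogue of 23 | C=C1CCCC(C)(C)[C@@H]2CC[C@@](C)([C@@H]3C(OC)O[C@@H](CO)[C@@H]3CC(=O)OC(C)(C)C)[C@H]12
F7 | step 16 | 5-carboxylic acid analogue of 23 | C=C1CCCC(C)(C)[C@@H]2CC[C@@](C)([C@@H]3C(OC)O[C@@H](C(=O)O)[C@@H]3CC(=O)OC(C)(C)C)[C@H]12
F8 | step 18 | α-hydroxy tert-butyl ester derived from 23 | C=C1CCCC(C)(C)[C@@H]2CC[C@@](C)([C@@H]3C(OC)O[C@@H](C(=O)OC)[C@@H]3[C@H](O)C(=O)OC(C)(C)C)[C@H]12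
F9 | step 18 | α-acetoxy tert-butyl ester derived from 23 | C=C1CCCC(C)(C)[C@@H]2CC[C@@](C)([C@@H]3C(OC)O[C@@H](C(=O)OC)[C@@H]3[C@H](OC(C)=O)C(=O)OC(C)(C)C)[C@H]12
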